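The numbers stand for no real mixture; the rest is arithmetic.

Solvolysis product is what is counted here, as a fraction of the charged starting material, in flasks that differ in how a charge goes in.

common to all: second nucleophile 0.0816 M; protic impurity 0.0340 M; time 30 s

| flask | starting material | first nucleophile | remark |
|---|---|---|---|
| ochre | 0.068 M (fed, over 25 s) | 0.0680 M | all else is in the flask from the start; the feed brings no volume worth counting |
| teal | 0.068 M | 0.0680 M (in portions, 5, over 25 s) | first portion at the start, last at 25 s |
| green | 0.068 M | 0.0680 M (fed, over 25 s) | all else is in the flask from the start; the feed brings no volume worth counting |
| violet | 0.068 M | 0.0680 M | everything together at the start |

    intermediate → solvolysis product (k1 = 120 s⁻¹)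
    second nucleophile + intermediate → other capture product (k2 = 100 M⁻¹ s⁻¹)
    crystals ⇌ target, rate k3*(cs3 - [target]) while solid is left; crystals form when [target] > cs3 (cs3 = 27 mM, k3 = 0.28 s⁻¹)
    starting material → intermediate (k4 = 0.54 s⁻¹)
    first nucleophile + intermediate ⇌ target (K5 = 26 M⁻¹, k5 = 290 M⁻¹ s⁻¹)
    starting material + protic impurity → quenched substrate (k6 = 0.44 M⁻¹ s⁻¹)

- amounts and yields of target count crystals too
- given per volume of solution although it is solid: crystals
- run time (ochre): 30 s

* the flask that comes out highest in amount of solvolysis product, in percent of the starting material charged; "all alike" if 1.5 percentage points covers them all (ochre / teal / green / violet / all alike)
* amount of solvolysis product at the end, in percent of the starting material charged, ochre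
* amount of solvolysis product at the end, in percent of the starting material charged, teal
* amount of solvolysis product at the end, in percent of the starting material charged, green
* amount of solvolysis product at the end, in percent of the starting material charged, violet

Two chemists argue over these flasks. The first holds that first nucleophile takes a kinetic share of intermediate, 13.3% at its full charge against solvolysis and second nucleophile. On that view violet ends near 79.0%, while green, with first nucleophile on average at half its charge during the feed, ends near 84.6%, a gap of 5.6 percentage points that is wider than the margin.

The second answers that this capture is reversible: target returns to intermediate at 11.2 s⁻¹, a lifetime far shorter than the run, so captured intermediate is lent and not lost, and the symmetric case, in which first nucleophile moves no share, is the zero of the scale. The first keeps one region for his view, where target stands above its solubility, 39.7% of the charge, and falls out as crystals; but target in violet, reckoned as if the whole charge were still starting material, is about 0.745%, far below that.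

I side with the second. Taking protic impurity and second nucleophile as pseudo-first-order partners at their charged amounts, starting material ionises with a share of 97.3% and intermediate solvolyses with a share of 93.6%. Their product, 91.1%, is the passage fraction, the share of the charge that gets through both forks, and since it holds no term for first nucleophile I give it to teal, green and violet. Ochre, fed over 25 s, should by my reckoning still hold about 0.498% of its charge as starting material at the end, so I put ochre at 90.7%, a drop inside the margin.

The forecast takes the same side: all alike, with ochre 90.9%, teal 91.3%, green 91.3% and violet 91.3%, on the ground that target is “a fast, reversible holding pool”. For green it stands 0.20 points above my figure.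

The flasks came out all alike: ochre 90.9%, teal 91.3%, green 91.3%, violet 91.3%. In violet at 30.0 s crystals stood at 0% of the charge, and taking their falling out away changes nothing between the flasks. A neighbour of green with protic impurity raised to 0.14 M has a passage fraction of 84.0%, and that flask gave 84.4%.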